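**Retrosynthetic overview**
1. Last bond: the ester C–O bond between O-2 of glycerol and the diterpenoid acid, formed directly on unprotected glycerol.
2. Ring A is closed last, as the C1=C10 alkene, by reductive coupling (McMurry) of a 1,6-keto-aldehyde.
3. The C9 quaternary centre comes from two successive enolate alkylations beside the ring-B ketone: CH3 first, then a chiral-pool C5 iodide that carries C13.
4. C4 (gem-dimethyl) and the C4–C5 bond come from conjugate addition of a C3 acetal Grignard reagent to (R)-pulegone, which supplies ring B and C8.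
5. Ring order: ring B is bought (pulegone ring); ring A is formed in the McMurry step.

Assumption: positions carry halimane numbering (ring A = C1–C5 and C10, ring B = C5–C10, C4 gem-dimethyl, C8 CH–CH3, C9 quaternary, C13 side-chain CH–CH3, C15 carboxyl), and the boronic acid catalyst of step 9 is a separately made reagent outside the numbered route.

**Step 1**
Reactants: 1 (R)-(+)-pulegone [(5R)-5-methyl-2-(propan-2-ylidene)cyclohexan-1-one]; 2 [2-(1,3-dioxan-2-yl)ethyl]magnesium bromide (commercial THF solution)
Product: 4 (2S,5R)-2-[4-(1,3-dioxan-2-yl)-2-methylbutan-2-yl]-5-methylcyclohexan-1-one, via bromomagnesium enolate 3 (not isolated)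
Conditions: 2 (1.5 equiv), CuBr·SMe2 (10 mol %), THF, −30 → 0 °C; H2O; then KOH, EtOH, reflux; chromatography
Reagents that add atoms: none
Why: Copper-catalysed conjugate (1,4-) addition of the Grignard reagent to the β,β-disubstituted enone creates the C4 quaternary carbon with both methyl groups in place, C8 is the untouched pulegone stereocentre, and the new α-stereocentre C5 is set by base equilibration to the 2,5-trans (diequatorial, menthone-type) ketone, expected about 85:15, the minor cis epimer being removed and re-equilibrated.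

**Step 2**
Reactants: 4 (2S,5R)-2-[4-(1,3-dioxan-2-yl)-2-methylbutan-2-yl]-5-methylcyclohexan-1-one
Product: 6 (2S,3R,6S)-6-[4-(1,3-dioxan-2-yl)-2-methylbutan-2-yl]-2,3-dimethylcyclohexan-1-one (major C2 epimer shown), via lithium enolate 5 (not isolated)
Conditions: LiN(iPr)2, THF, −78 °C; MeI, −78 → 0 °C
Reagents that add atoms: iodomethane (CI)
Why: Kinetic enolate alkylation: LiN(iPr)2 deprotonates only the unhindered CH2 (C9) because the other α-carbon (C5) is shielded by the tertiary alkyl group, so C5 is untouched, and the configuration of the new methine is irrelevant because it becomes the enolate carbon of step 5.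

**Step 3**
Reactants: 7 (R)-3-methylglutaric acid monomethyl ester [(3R)-5-methoxy-3-methyl-5-oxopentanoic acid]
Product: 8 methyl (3R)-5-hydroxy-3-methylpentanoate
Conditions: BH3·SMe2, THF, 0 → 23 °C; MeOH
Reagents that add atoms: none
Why: Chemoselective borane reduction of a carboxylic acid in the presence of a methyl ester; the stereocentre (later C13) is not involved.

**Step 4**
Reactants: 8 methyl (3R)-5-hydroxy-3-methylpentanoate
Product: 9 methyl (3S)-5-iodo-3-methylpentanoate
Conditions: I2, PPh3, imidazole, CH2Cl2, 0 → 23 °C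
Reagents that add atoms: iodine ([I][I])
Why: Appel-type (Garegg–Samuelsson) iodination of the primary alcohol by SN2 at CH2; the stereocentre is untouched and its descriptor changes from R to S only because iodine reverses the CIP priorities.

**Step 5**
Reactants: 6 (2S,3R,6S)-6-[4-(1,3-dioxan-2-yl)-2-methylbutan-2-yl]-2,3-dimethylcyclohexan-1-one; 9 methyl (3S)-5-iodo-3-methylpentanoate
Product: 11 methyl (3R)-5-[(1R,3S,6R)-3-[4-(1,3-dioxan-2-yl)-2-methylbutan-2-yl]-1,6-dimethyl-2-oxocyclohexyl]-3-methylpentanoate, via potassium enolate 10 (not isolated)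
Conditions: KN(SiMe3)2, THF, −78 → 0 °C; 9 (1.5 equiv), DMPU, −40 → 23 °C; chromatography
Reagents that add atoms: none
Why: C-alkylation of the tetrasubstituted enolate (formed at C9 only, since an enolate towards C5 would place the tertiary alkyl group cis to the O–K group) sets the C9 quaternary centre by axial (antiparallel) attack on the half-chair that keeps the C5 chain and the C8 methyl pseudo-equatorial, that is on the face anti to the C5 chain (in the alternative half-chair this chain blocks the opposite face in a 1,3-relationship), so the side chain ends trans to the C5 chain and cis to the C8 methyl with the C9 methyl trans to the C8 methyl as in the target (expected about 5:1, minor epimer removed), while C13 arrives intact from 9.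

**Step 6**
Reactants: 11 methyl (3R)-5-[(1R,3S,6R)-3-[4-(1,3-dioxan-2-yl)-2-methylbutan-2-yl]-1,6-dimethyl-2-oxocyclohexyl]-3-methylpentanoate
Product: 12 methyl (3R)-5-[(1R,3S,6R)-1,6-dimethyl-3-(2-methyl-5-oxopentan-2-yl)-2-oxocyclohexyl]-3-methylpentanoate
Conditions: 1 M HCl, THF, 40 °C
Reagents that add atoms: water (O)
Why: Acid-catalysed acetal hydrolysis frees the aldehyde (C1) while the methyl ester and the hindered ketone survive dilute acid, and enolisation towards the shielded C5 is too slow to erode that centre.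

**Step 7**
Reactants: 12 methyl (3R)-5-[(1R,3S,6R)-1,6-dimethyl-3-(2-methyl-5-oxopentan-2-yl)-2-oxocyclohexyl]-3-methylpentanoate
Product: 13 methyl (3R)-3-methyl-5-[(1R,2R,4aS)-1,2,5,5-tetramethyl-1,2,3,4,4a,5,6,7-octahydronaphthalen-1-yl]pentanoate
Conditions: TiCl3(DME)1.5, Zn–Cu couple, DME, reflux, slow addition of 12 (high dilution)
Reagents that add atoms: none
Why: Intramolecular McMurry coupling of the 1,6-keto-aldehyde closes ring A and fixes the double bond at C1=C10 with no regioisomer possible; no stereocentre is formed, and the neighbouring C5 and C9 centres are not enolised by low-valent titanium.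

**Step 8**
Reactants: 13 methyl (3R)-3-methyl-5-[(1R,2R,4aS)-1,2,5,5-tetramethyl-1,2,3,4,4a,5,6,7-octahydronaphthalen-1-yl]pentanoate
Product: 14 (3R)-3-methyl-5-[(1R,2R,4aS)-1,2,5,5-tetramethyl-1,2,3,4,4a,5,6,7-octahydronaphthalen-1-yl]pentanoic acid
Conditions: LiOH, THF/MeOH/H2O, 40 °C; then 1 M HCl to pH 3, 0 °C
Reagents that add atoms: lithium hydroxide ([Li+].[OH-])
Why: Saponification (ester hydrolysis) under mild base leaves the trisubstituted alkene and all stereocentres alone, and the cold, brief acidification avoids migration of the C1=C10 double bond.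

**Step 9**
Reactants: 14 (3R)-3-methyl-5-[(1R,2R,4aS)-1,2,5,5-tetramethyl-1,2,3,4,4a,5,6,7-octahydronaphthalen-1-yl]pentanoic acid; 15 glycerol (propane-1,2,3-triol)
Product: 17 1,3-dihydroxypropan-2-yl (3R)-3-methyl-5-[(1R,2R,4aS)-1,2,5,5-tetramethyl-1,2,3,4,4a,5,6,7-octahydronaphthalen-1-yl]pentanoate (target), via O-acylisourea 16 (not isolated)
Conditions: N,N'-diisopropylcarbodiimide (1.2 equiv), CH2Cl2, 0 °C; then 15 (3 equiv, dry), {2-[4-(dimethylamino)pyridin-3-yl]phenyl}boronic acid (10 mol %), 4 Å MS, 0 °C; chromatography on B(OH)3-impregnated silica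
Reagents that add atoms: none
Why: Proposed new method: a bifunctional boronic acid/aminopyridine catalyst for direct 2-O-selective acylation of unprotected glycerol, which forms the key ester C–O bond in one step: trigonal boron (O–B–O near 120°) condenses reversibly with the two primary hydroxyls as a six-membered 1,3,2-dioxaborinane, which carries the otherwise insoluble glycerol into CH2Cl2 and switches off the boron-bound primary oxygens, while the pyridine nitrogen of the same molecule (kept from chelating boron by the twisted biaryl) takes the acyl group from O-acylisourea 16 and hands it intramolecularly to the only free hydroxyl, the C2–OH lying over boron; boronate exchange with fresh glycerol releases 17 and turns the catalyst over, and the low temperature and absence of free base suppress 2→1 acyl migration; the closest known reaction types are Steglich (carbodiimide/4-aminopyridine) esterification, transient boronic-ester masking of diols and borinic-acid-catalysed regioselective acylation of polyols; no new stereocentre is formed.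

**Compound list**
1 | (R)-(+)-pulegone, (5R)-5-methyl-2-(propan-2-ylidene)cyclohexan-1-one | C[C@@H]1CCC(=C(C)C)C(=O)C1 | starting material
2 | [2-(1,3-dioxan-2-yl)ethyl]magnesium bromide | Br[Mg]CCC1OCCCO1 | starting material
3 | bromomagnesium enolate of 4, bromo{[(5R)-2-[4-(1,3-dioxan-2-yl)-2-methylbutan-2-yl]-5-methylcyclohex-1-en-1-yl]oxy}magnesium | C[C@@H]1CCC(C(C)(C)CCC2OCCCO2)=C(O[Mg]Br)C1 | intermediate
4 | (2S,5R)-2-[4-(1,3-dioxan-2-yl)-2-methylbutan-2-yl]-5-methylcyclohexan-1-one | C[C@@H]1CC[C@@H](C(C)(C)CCC2OCCCO2)C(=O)C1 | intermediate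
5 | lithium enolate of 4, lithium (3R,6S)-6-[4-(1,3-dioxan-2-yl)-2-methylbutan-2-yl]-3-methylcyclohex-1-en-1-olate | C[C@@H]1CC[C@@H](C(C)(C)CCC2OCCCO2)C(O[Li])=C1 | intermediate
6 | (2S,3R,6S)-6-[4-(1,3-dioxan-2-yl)-2-methylbutan-2-yl]-2,3-dimethylcyclohexan-1-one (major C2 epimer) | C[C@@H]1CC[C@@H](C(C)(C)CCC2OCCCO2)C(=O)[C@H]1C | intermediate
7 | (R)-3-methylglutaric acid monomethyl ester, (3R)-5-methoxy-3-methyl-5-oxopentanoic acid | C[C@H](CC(=O)O)CC(=O)OC | starting material
8 | methyl (3R)-5-hydroxy-3-methylpentanoate | C[C@H](CCO)CC(=O)OC | intermediate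
9 | methyl (3S)-5-iodo-3-methylpentanoate | C[C@H](CCI)CC(=O)OC | intermediate
10 | potassium enolate of 6, potassium (3R,6S)-6-[4-(1,3-dioxan-2-yl)-2-methylbutan-2-yl]-2,3-dimethylcyclohex-1-en-1-olate | C[C@@H]1CC[C@@H](C(C)(C)CCC2OCCCO2)C(O[K])=C1C | intermediate
11 | methyl (3R)-5-[(1R,3S,6R)-3-[4-(1,3-dioxan-2-yl)-2-methylbutan-2-yl]-1,6-dimethyl-2-oxocyclohexyl]-3-methylpentanoate | COC(=O)C[C@H](C)CC[C@@]1(C)C(=O)[C@H](C(C)(C)CCC2OCCCO2)CC[C@H]1C | intermediate
12 | methyl (3R)-5-[(1R,3S,6R)-1,6-dimethyl-3-(2-methyl-5-oxopentan-2-yl)-2-oxocyclohexyl]-3-methylpentanoate | COC(=O)C[C@H](C)CC[C@@]1(C)C(=O)[C@H](C(C)(C)CCC=O)CC[C@H]1C | intermediate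
13 | methyl (3R)-3-methyl-5-[(1R,2R,4aS)-1,2,5,5-tetramethyl-1,2,3,4,4a,5,6,7-octahydronaphthalen-1-yl]pentanoate | COC(=O)C[C@H](C)CC[C@@]1(C)C2=CCCC(C)(C)[C@@H]2CC[C@H]1C | intermediate
14 | (3R)-3-methyl-5-[(1R,2R,4aS)-1,2,5,5-tetramethyl-1,2,3,4,4a,5,6,7-octahydronaphthalen-1-yl]pentanoic acid | OC(=O)C[C@H](C)CC[C@@]1(C)C2=CCCC(C)(C)[C@@H]2CC[C@H]1C | intermediate
15 | glycerol, propane-1,2,3-triol | OCC(O)CO | starting material
16 | O-acylisourea of 14 with N,N'-diisopropylcarbodiimide | CC(C)N=C(NC(C)C)OC(=O)C[C@H](C)CC[C@@]1(C)C2=CCCC(C)(C)[C@@H]2CC[C@H]1C | intermediate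
17 | 1,3-dihydroxypropan-2-yl (3R)-3-methyl-5-[(1R,2R,4aS)-1,2,5,5-tetramethyl-1,2,3,4,4a,5,6,7-octahydronaphthalen-1-yl]pentanoate | C[C@H](CC[C@@]1(C)C2=CCCC(C)(C)[C@@H]2CC[C@H]1C)CC(=O)OC(CO)CO | target

**Step count**
Total steps: 9. Longest linear sequence: 7 steps (1 → 4 → 6 → 11 → 12 → 13 → 14 → 17; the side-chain branch 7 → 8 → 9 → 11 → 17 is equally long).

**Three steps most likely to fail, with fallbacks**

Step 9 (the new 2-O-selective esterification). The risks are competing acylation of a primary hydroxyl, 2→1 acyl migration and slow catalyst turnover. The fallback uses known chemistry, sets out from 14 and comes back at 17. Acid 14 is esterified (N,N'-dicyclohexylcarbodiimide, 4-(dimethylamino)pyridine, CH2Cl2) with commercial cis-2-phenyl-1,3-dioxan-5-ol (cis-1,3-O-benzylideneglycerol), whose only free hydroxyl is the glycerol C2–OH. This gives cis-2-phenyl-1,3-dioxan-5-yl (3R)-3-methyl-5-[(1R,2R,4aS)-1,2,5,5-tetramethyl-1,2,3,4,4a,5,6,7-octahydronaphthalen-1-yl]pentanoate F1. The benzylidene acetal is then removed with B(OH)3 in B(OMe)3 at 90 °C followed by water, the established non-migrating deprotection for 2-monoacylglycerols, which also spares the alkene, giving 17.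

Step 5 (alkylation that sets the C9 quaternary centre). The risks are low SN2 reactivity of an unactivated primary iodide towards a hindered tetrasubstituted enolate, and only moderate facial selectivity. The fallback sets out from 6 and comes back at 11; it replaces the SN2 step by a conjugate addition and moves C13 from chiral-pool to catalyst control. The enolate of 6 is added to but-3-en-2-one (catalytic KOtBu, tBuOH/THF, 0 °C; same axial facial preference, and the hindered ring ketone does not undergo aldol closure) to give (2R,3R,6S)-6-[4-(1,3-dioxan-2-yl)-2-methylbutan-2-yl]-2,3-dimethyl-2-(3-oxobutyl)cyclohexan-1-one F2. Horner–Wadsworth–Emmons olefination of the methyl ketone (trimethyl phosphonoacetate, NaH, THF) gives methyl (2E)-5-[(1R,3S,6R)-3-[4-(1,3-dioxan-2-yl)-2-methylbutan-2-yl]-1,6-dimethyl-2-oxocyclohexyl]-3-methylpent-2-enoate F3. Copper hydride-catalysed asymmetric 1,4-reduction (CuCl, NaOtBu, the enantiomer of 2,2'-bis(di-p-tolylphosphino)-1,1'-binaphthyl that gives 3R, polymethylhydrosiloxane) then gives 11.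

Step 7 (McMurry ring closure). The risks are partial reduction of the methyl ester by low-valent titanium and sluggish coupling at the doubly flanked ketone. The fallback sets out from 12 and comes back at 13; it splits the reductive coupling into an ester-tolerant pinacol closure and a separate deoxygenation. SmI2 (THF, tBuOH, −78 → 0 °C) gives the cis-diol methyl (3R)-5-[(1R,2R,4aS)-8,8a-cis-dihydroxy-1,2,5,5-tetramethyldecahydronaphthalen-1-yl]-3-methylpentanoate F4 (hydroxyls drawn trans to H-4a; either cis-diol serves). 1,1'-Thiocarbonyldiimidazole (toluene, 90 °C) converts it into the 8,8a-cyclic thionocarbonate of that diol F5, and Corey–Winter elimination with P(OMe)3 at reflux gives 13.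

**Further compounds**
F1 | step 9 | cis-2-phenyl-1,3-dioxan-5-yl (3R)-3-methyl-5-[(1R,2R,4aS)-1,2,5,5-tetramethyl-1,2,3,4,4a,5,6,7-octahydronaphthalen-1-yl]pentanoate | C[C@H](CC[C@@]1(C)C2=CCCC(C)(C)[C@@H]2CC[C@H]1C)CC(=O)O[C@H]1CO[C@@H](c2ccccc2)OC1
F2 | step 5 | (2R,3R,6S)-6-[4-(1,3-dioxan-2-yl)-2-methylbutan-2-yl]-2,3-dimethyl-2-(3-oxobutyl)cyclohexan-1-one | CC(=O)CC[C@@]1(C)C(=O)[C@H](C(C)(C)CCC2OCCCO2)CC[C@H]1C
F3 | step 5 | methyl (2E)-5-[(1R,3S,6R)-3-[4-(1,3-dioxan-2-yl)-2-methylbutan-2-yl]-1,6-dimethyl-2-oxocyclohexyl]-3-methylpent-2-enoate | COC(=O)/C=C(\C)CC[C@@]1(C)C(=O)[C@H](C(C)(C)CCC2OCCCO2)CC[C@H]1C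
F4 | step 7 | methyl (3R)-5-[(1R,2R,4aS)-8,8a-cis-dihydroxy-1,2,5,5-tetramethyldecahydronaphthalen-1-yl]-3-methylpentanoate (hydroxyls trans to H-4a) | COC(=O)C[C@H](C)CC[C@@]1(C)[C@@]2(O)[C@H](O)CCC(C)(C)[C@@H]2CC[C@H]1C
F5 | step 7 | 8,8a-cyclic thionocarbonate of F4 | COC(=O)C[C@H](C)CC[C@@]1(C)[C@@]23OC(=S)O[C@@H]2CCC(C)(C)[C@@H]3CC[C@H]1C
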